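**Retrosynthetic overview**

1. Target 19 ← acetylation, Wittig methylenation at C8 (adds C17), saponification with C9 equilibration, and C6 deoxygenation ← bicyclic 6-hydroxy-8-ketone 14 (17-norlabdane, labdane numbering throughout).
2. 14 ← convergent [3+3] closure of ring B: C6–C7 (ene-type aldol addition) and C9–C10 (cation/enol silane alkylation) join ring-A aldehyde 6 and the geranyl-derived enol silane 12.
3. Enabling feature: C8 of ring B carries an exocyclic one-carbon unit between C7H2 and C9H, so at the ketone level C7–C8–C9 is an acetone-type 1,3-bis-nucleophile; C6 (as CHO on C5) and the methyl-bearing quaternary C10 (as tertiary cation) of ring A are the matching 1,3-bis-electrophile.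
4. 6 ← enantioselective Diels–Alder reaction of diene 3 with enal ester 4 (C4/C5 trans relation from the E enal), then hydrogenation; 12 ← geranyl benzoate 7 by ozonolysis, methyl-ketone Wittig homologation and kinetic silylation.
5. Ring order: ring A (step 3), then ring B (step 8).

Key step: step 8

Remark: compounds 1, 4 and 7 are taken as commercial; the silyl-bearing carbon of 5, 6 and 13 (later C10, ionised in step 8) and the carbinol carbon of 13–15 (later C6, reduced in step 10) form as inconsequential epimer mixtures and carry no descriptor in the SMILES, and C9 of 14–16 is drawn in its thermodynamic configuration, reached in step 11.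

**Route**

Step 1
Reactants: 1 pent-4-en-2-ol
Product: 2 pent-4-en-2-one
Conditions: DMP, NaHCO3, CH2Cl2, 0 °C to rt
Reagents that add atoms: none
Why: Dess–Martin oxidation of a secondary alcohol under buffered conditions should give the β,γ-unsaturated ketone without migration of the double bond into conjugation.

Step 2
Reactants: 2 pent-4-en-2-one
Product: 3 (3Z)-4-[(tert-butyldimethylsilyl)oxy]penta-1,3-diene
Conditions: TBSOTf, Et3N, CH2Cl2, −78 to 0 °C
Reagents that add atoms: tert-butyldimethylsilyl trifluoromethanesulfonate, CC(C)(C)[Si](C)(C)OS(=O)(=O)C(F)(F)F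
Why: Soft enolisation (silyl triflate and amine) removes the doubly activated C3–H between carbonyl and vinyl group, so the through-conjugated silyl dienol ether should form regioselectively.

Step 3
Reactants: 3 (3Z)-4-[(tert-butyldimethylsilyl)oxy]penta-1,3-diene; 4 ethyl (2E)-2-methyl-4-oxobut-2-enoate
Product: 5 ethyl (1R,6S)-5-[(tert-butyldimethylsilyl)oxy]-6-formyl-1,5-dimethylcyclohex-3-ene-1-carboxylate (epimers at C5)
Conditions: (S)-o-tolyl-CBS-oxazaborolidine·HNTf2 (20 mol %), CH2Cl2, −78 to −40 °C
Reagents that add atoms: none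
Why: Catalytic enantioselective Diels–Alder reaction in which the CH2 terminus of the 1-oxygenated diene bonds to the β-carbon of the catalyst-bound enal (ortho regiochemistry), the E geometry of 4 is transferred stereospecifically as the trans relation of CHO and CO2Et (C5 and C4 of the target), and the catalyst face selection sets the absolute configuration (the antipodal catalyst is used if the opposite sense is found).

Step 4
Reactants: 5 ethyl (1R,6S)-5-[(tert-butyldimethylsilyl)oxy]-6-formyl-1,5-dimethylcyclohex-3-ene-1-carboxylate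
Product: 6 ethyl (1R,2S)-3-[(tert-butyldimethylsilyl)oxy]-2-formyl-1,3-dimethylcyclohexane-1-carboxylate (epimers at C3)
Conditions: H2 (1 atm), 5% Rh/Al2O3, EtOAc, rt
Reagents that add atoms: none
Why: Heterogeneous hydrogenation should saturate the cis-disubstituted ring alkene under neutral conditions that leave the aldehyde and its epimerisable α-centre untouched.

Step 5
Reactants: 7 geranyl benzoate [(2E)-3,7-dimethylocta-2,6-dien-1-yl benzoate]
Product: 9 (2E)-3-methyl-6-oxohex-2-en-1-yl benzoate, via ozonide 8 (not isolated)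
Conditions: O3 (1 equiv), pyridine, CH2Cl2, −78 °C; then PPh3, −78 °C to rt
Reagents that add atoms: ozone, [O-][O+]=O
Why: Ozonolysis should cleave the electron-rich isopropylidene alkene selectively over the alkene deactivated by the allylic benzoate, whose E geometry is not touched.

Step 6
Reactants: 9 (2E)-3-methyl-6-oxohex-2-en-1-yl benzoate
Product: 11 (2E)-3-methyl-7-oxooct-2-en-1-yl benzoate, via enol ether 10 (not isolated)
Conditions: [Ph3PCH(OMe)CH3]Cl, NaN(SiMe3)2, THF, −78 to 0 °C; then 1 M HCl, THF, rt
Reagents that add atoms: (1-methoxyethyl)triphenylphosphonium chloride, COC(C)[P+](c1ccccc1)(c1ccccc1)c1ccccc1.[Cl-]; water, O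
Why: Wittig reaction with an α-methoxyalkylidene ylide followed by enol ether hydrolysis should turn the aldehyde carbon into the CH2 next to a new acetyl group, giving the methyl ketone that holds C7, C8 and C9.

Step 7
Reactants: 11 (2E)-3-methyl-7-oxooct-2-en-1-yl benzoate
Product: 12 (2E)-3-methyl-7-[(triisopropylsilyl)oxy]octa-2,7-dien-1-yl benzoate
Conditions: LiN(iPr)2, THF, −78 °C; then TIPSOTf
Reagents that add atoms: triisopropylsilyl trifluoromethanesulfonate, CC(C)[Si](C(C)C)(C(C)C)OS(=O)(=O)C(F)(F)F
Why: Kinetic deprotonation of the methyl ketone at the methyl group and O-silylation should give the terminal enol silane, the bulky silyl group being chosen to disfavour silyl transfer in step 8.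

Step 8
Reactants: 6 ethyl (1R,2S)-3-[(tert-butyldimethylsilyl)oxy]-2-formyl-1,3-dimethylcyclohexane-1-carboxylate; 12 (2E)-3-methyl-7-[(triisopropylsilyl)oxy]octa-2,7-dien-1-yl benzoate
Product: 14 ethyl (13E)-15-(benzoyloxy)-6-hydroxy-8-oxo-17-norlabd-13-en-18-oate, via ene adduct silyl enol ether 13 (not isolated)
Conditions: Me2AlCl, CH2Cl2, −78 °C; then SnCl4, 2,6-di-tert-butyl-4-methylpyridine, −78 to −20 °C; aq. NaHCO3
Reagents that add atoms: none
Why: Proposed new method: a one-flask formal [3+3] annulation that couples a prototropic (ene-type) aldol addition of a bulky silyl enol ether to an aldehyde with an intramolecular Lewis-acid-mediated α-tert-alkylation of the relayed silyl enol ether, the closest known cascades being the Lewis-acid-induced sequential ene annulation of alkenes with enals (methylenecyclohexane annulation) and cation–olefin cyclisations terminated by silyl enol ethers. Me2AlCl activates the hindered aldehyde of 6, the CH2 terminus of 12 attacks it while a C9–H is passed to oxygen (methane leaves aluminium), so C6–C7 forms and the enol silane is relayed to C8=C9 in 13. SnCl4 then ionises the tertiary silyl ether at C10 and the tethered enol silane closes ring B in a 6-(enol-endo) cation–olefin mode through a chair transition state, the silyl group being lost to give the C8 ketone. The C5 stereocentre keeps the chain equatorial and the axial C4 methyl shields the β face, so C9 should add to C10 anti to it and give the trans-decalin with the 10β-methyl group; C9, formed next to the ketone, is corrected by equilibration in step 11, and the C6 carbinol centre is removed in step 10. The step needs aldehyde addition before ionisation, secured by adding the ionising promoter only after the ene stage at −78 °C, and C- rather than O-alkylation of the terminating group, secured by the silylated enol oxygen.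

Step 9
Reactants: 14 ethyl (13E)-15-(benzoyloxy)-6-hydroxy-8-oxo-17-norlabd-13-en-18-oate
Product: 15 ethyl (13E)-15-(benzoyloxy)-6-[(1H-imidazol-1-ylcarbonothioyl)oxy]-8-oxo-17-norlabd-13-en-18-oate
Conditions: 1,1'-thiocarbonyldiimidazole, DMAP (cat.), 1,2-dichloroethane, 60 °C
Reagents that add atoms: 1,1'-thiocarbonyldiimidazole, S=C(n1ccnc1)n1ccnc1
Why: Thioacylation of the secondary alcohol under nearly neutral conditions should give the radical precursor for the Barton–McCombie deoxygenation.

Step 10
Reactants: 15 ethyl (13E)-15-(benzoyloxy)-6-[(1H-imidazol-1-ylcarbonothioyl)oxy]-8-oxo-17-norlabd-13-en-18-oate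
Product: 16 ethyl (13E)-15-(benzoyloxy)-8-oxo-17-norlabd-13-en-18-oate
Conditions: Bu3SnH, AIBN (cat.), toluene, 100 °C
Reagents that add atoms: none
Why: Barton–McCombie radical deoxygenation should replace the C6 oxygen by hydrogen without touching the ketone, the esters or the trisubstituted alkene.

Step 11
Reactants: 16 ethyl (13E)-15-(benzoyloxy)-8-oxo-17-norlabd-13-en-18-oate
Product: 17 (13E)-15-hydroxy-8-oxo-17-norlabd-13-en-18-oic acid
Conditions: KOH, EtOH–H2O, reflux; then aq. HCl to pH 3
Reagents that add atoms: potassium hydroxide, [K+].[OH-]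
Why: Saponification should cleave both the benzoate and the equatorial C18 ethyl ester, and the basic medium should equilibrate the ketone α-centre C9 to the more stable equatorial side chain (9α-H).

Step 12
Reactants: 17 (13E)-15-hydroxy-8-oxo-17-norlabd-13-en-18-oic acid
Product: 18 (13E)-15-hydroxylabda-8(17),13-dien-18-oic acid
Conditions: Ph3PCH3Br (excess), KOtBu, THF–toluene, 70 °C; aq. NH4Cl then dilute HCl
Reagents that add atoms: methyltriphenylphosphonium bromide, C[P+](c1ccccc1)(c1ccccc1)c1ccccc1.[Br-]
Why: Wittig methylenation of the 8-ketone with excess ylide (which also deprotonates the acid and the alcohol) should install the exocyclic C8=C17 alkene.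

Step 13
Reactants: 18 (13E)-15-hydroxylabda-8(17),13-dien-18-oic acid
Product: 19 (4R,5R,9S,10R,13E)-15-acetoxylabda-8(17),13-dien-18-oic acid (target, CNP0190226.3)
Conditions: Ac2O, pyridine, DMAP (cat.), CH2Cl2, 0 °C; aq. NaHCO3–THF, then dilute HCl
Reagents that add atoms: acetic anhydride, CC(=O)OC(C)=O
Why: Acetylation of the primary allylic alcohol, with hydrolysis of any mixed anhydride at the hindered carboxyl group during work-up, should give the target.

**Compound list**

1 | pent-4-en-2-ol | C=CCC(C)O | starting material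
2 | pent-4-en-2-one | C=CCC(C)=O | intermediate
3 | (3Z)-4-[(tert-butyldimethylsilyl)oxy]penta-1,3-diene | C=C/C=C(\O[Si](C)(C)C(C)(C)C)C | intermediate
4 | ethyl (2E)-2-methyl-4-oxobut-2-enoate | O=C/C=C(\C)C(=O)OCC | starting material
5 | ethyl (1R,6S)-5-[(tert-butyldimethylsilyl)oxy]-6-formyl-1,5-dimethylcyclohex-3-ene-1-carboxylate (C5 epimers) | O=C[C@@H]1C(C)(O[Si](C)(C)C(C)(C)C)C=CC[C@@]1(C)C(=O)OCC | intermediate
6 | ethyl (1R,2S)-3-[(tert-butyldimethylsilyl)oxy]-2-formyl-1,3-dimethylcyclohexane-1-carboxylate (C3 epimers; C1, C2, C3 become C4, C5, C10) | O=C[C@@H]1C(C)(O[Si](C)(C)C(C)(C)C)CCC[C@@]1(C)C(=O)OCC | intermediate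
7 | geranyl benzoate, (2E)-3,7-dimethylocta-2,6-dien-1-yl benzoate | CC(C)=CCC/C(C)=C/COC(=O)c1ccccc1 | starting material
8 | (2E)-5-(5,5-dimethyl-1,2,4-trioxolan-3-yl)-3-methylpent-2-en-1-yl benzoate (ozonide) | CC1(C)OOC(CC/C(C)=C/COC(=O)c2ccccc2)O1 | intermediate (not isolated)
9 | (2E)-3-methyl-6-oxohex-2-en-1-yl benzoate | O=CCC/C(C)=C/COC(=O)c1ccccc1 | intermediate
10 | (2E)-7-methoxy-3-methylocta-2,6-dien-1-yl benzoate (6E/6Z) | COC(C)=CCC/C(C)=C/COC(=O)c1ccccc1 | intermediate (not isolated)
11 | (2E)-3-methyl-7-oxooct-2-en-1-yl benzoate | CC(=O)CCC/C(C)=C/COC(=O)c1ccccc1 | intermediate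
12 | (2E)-3-methyl-7-[(triisopropylsilyl)oxy]octa-2,7-dien-1-yl benzoate | C=C(O[Si](C(C)C)(C(C)C)C(C)C)CCC/C(C)=C/COC(=O)c1ccccc1 | intermediate
13 | ethyl (1R,2R)-2-[(7E)-9-(benzoyloxy)-1-hydroxy-7-methyl-3-[(triisopropylsilyl)oxy]nona-3,7-dien-1-yl]-3-[(tert-butyldimethylsilyl)oxy]-1,3-dimethylcyclohexane-1-carboxylate (ene adduct, formed as its aluminium alkoxide) | OC(CC(O[Si](C(C)C)(C(C)C)C(C)C)=CCC/C(C)=C/COC(=O)c1ccccc1)[C@@H]1C(C)(O[Si](C)(C)C(C)(C)C)CCC[C@@]1(C)C(=O)OCC | intermediate (not isolated)
14 | ethyl (13E)-15-(benzoyloxy)-6-hydroxy-8-oxo-17-norlabd-13-en-18-oate (C6 epimers) | O=C1CC(O)[C@@H]2[C@](C)(CCC[C@@]2(C)C(=O)OCC)[C@H]1CC/C(C)=C/COC(=O)c1ccccc1 | intermediate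
15 | ethyl (13E)-15-(benzoyloxy)-6-[(1H-imidazol-1-ylcarbonothioyl)oxy]-8-oxo-17-norlabd-13-en-18-oate | O=C1CC(OC(=S)n3ccnc3)[C@@H]2[C@](C)(CCC[C@@]2(C)C(=O)OCC)[C@H]1CC/C(C)=C/COC(=O)c1ccccc1 | intermediate
16 | ethyl (13E)-15-(benzoyloxy)-8-oxo-17-norlabd-13-en-18-oate | O=C1CC[C@@H]2[C@](C)(CCC[C@@]2(C)C(=O)OCC)[C@H]1CC/C(C)=C/COC(=O)c1ccccc1 | intermediate
17 | (13E)-15-hydroxy-8-oxo-17-norlabd-13-en-18-oic acid | O=C1CC[C@@H]2[C@](C)(CCC[C@@]2(C)C(=O)O)[C@H]1CC/C(C)=C/CO | intermediate
18 | (13E)-15-hydroxylabda-8(17),13-dien-18-oic acid | C=C1CC[C@@H]2[C@](C)(CCC[C@@]2(C)C(=O)O)[C@H]1CC/C(C)=C/CO | intermediate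
19 | (4R,5R,9S,10R,13E)-15-acetoxylabda-8(17),13-dien-18-oic acid | C=C1CC[C@@H]2[C@](C)(CCC[C@@]2(C)C(=O)O)[C@H]1CC/C(C)=C/COC(C)=O | target

**Step count**

Total steps: 13. Longest linear sequence: 10 steps (steps 1–4 and 8–13).

**Steps most likely to fail, with fallbacks**

Step 8 (proposed new method). Silyl transfer (Mukaiyama-type aldol) may compete with the ene pathway and destroy the enol silane needed for ring closure; the tertiary cation may eliminate or be trapped by the ester carbonyl before C–C bond formation. The fallback sets out from 6 and the methyl ketone 11 and uses known steps one at a time. The kinetic lithium enolate of 11 (LiN(iPr)2, THF, −78 °C) should add to aldehyde 6 in a directed aldol reaction to give ethyl (1R,2R)-2-[(7E)-9-(benzoyloxy)-1-hydroxy-7-methyl-3-oxonon-7-en-1-yl]-3-[(tert-butyldimethylsilyl)oxy]-1,3-dimethylcyclohexane-1-carboxylate F1. Silylation (TESOTf, 2,6-lutidine) should give its triethylsilyl ether F2. Kinetic deprotonation on the side remote from the silyloxy-bearing carbon (LiN(iPr)2, Me3SiCl, −78 °C) should give the trimethylsilyl enol ether towards C9, F3. TiCl4 in CH2Cl2 at −78 °C should then ionise the tertiary silyl ether and effect the intramolecular α-tert-alkylation to ethyl (13E)-15-(benzoyloxy)-8-oxo-6-[(triethylsilyl)oxy]-17-norlabd-13-en-18-oate F4. Desilylation with HF·pyridine comes back to the route at 14.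

Step 3. The diene terminus that bears both methyl and silyloxy groups may react sluggishly, and 1,2-addition of the dienol ether to the aldehyde (vinylogous aldol) may compete, with loss of enantiocontrol. The fallback sets out from 3 and 4 and replaces asymmetric catalysis by resolution. Uncatalysed thermal cycloaddition (toluene, 80–110 °C) should give racemic ethyl (1R*,6S*)-5-[(tert-butyldimethylsilyl)oxy]-6-formyl-1,5-dimethylcyclohex-3-ene-1-carboxylate F5. Condensation with (1R,2R)-N,N'-dimethyl-1,2-diphenylethane-1,2-diamine (MgSO4, CH2Cl2) should give two diastereomeric imidazolidines, from which ethyl (1R,6R)-5-[(tert-butyldimethylsilyl)oxy]-6-[(4R,5R)-1,3-dimethyl-4,5-diphenylimidazolidin-2-yl]-1,5-dimethylcyclohex-3-ene-1-carboxylate F6 is separated by chromatography. Mild acid hydrolysis (aqueous citric acid) comes back to the route at 5.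

Step 9. β-Elimination of the activated hydroxyl next to the ketone may overtake thioacylation, or follow it. The fallback sets out from 14 and makes that elimination the intended path. Acid-catalysed dehydration (TsOH cat., benzene, 50 °C) should give the enone ethyl (13E)-15-(benzoyloxy)-8-oxo-17-norlabda-6,13-dien-18-oate F7. Chemoselective conjugate reduction with [(Ph3P)CuH]6 (benzene, H2O) should leave the trisubstituted alkene and the esters alone and comes back to the route at 16.

**Further compounds**

F1 | step 8 | ethyl (1R,2R)-2-[(7E)-9-(benzoyloxy)-1-hydroxy-7-methyl-3-oxonon-7-en-1-yl]-3-[(tert-butyldimethylsilyl)oxy]-1,3-dimethylcyclohexane-1-carboxylate | OC(CC(=O)CCC/C(C)=C/COC(=O)c1ccccc1)[C@@H]1C(C)(O[Si](C)(C)C(C)(C)C)CCC[C@@]1(C)C(=O)OCC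
F2 | step 8 | triethylsilyl ether of F1 | CC[Si](CC)(CC)OC(CC(=O)CCC/C(C)=C/COC(=O)c1ccccc1)[C@@H]1C(C)(O[Si](C)(C)C(C)(C)C)CCC[C@@]1(C)C(=O)OCC
F3 | step 8 | trimethylsilyl enol ether of F2 (enol double bond towards C9) | CC[Si](CC)(CC)OC(CC(O[Si](C)(C)C)=CCC/C(C)=C/COC(=O)c1ccccc1)[C@@H]1C(C)(O[Si](C)(C)C(C)(C)C)CCC[C@@]1(C)C(=O)OCC
F4 | step 8 | ethyl (13E)-15-(benzoyloxy)-8-oxo-6-[(triethylsilyl)oxy]-17-norlabd-13-en-18-oate | O=C1CC(O[Si](CC)(CC)CC)[C@@H]2[C@](C)(CCC[C@@]2(C)C(=O)OCC)[C@H]1CC/C(C)=C/COC(=O)c1ccccc1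
F5 | step 3 | racemic ethyl (1R*,6S*)-5-[(tert-butyldimethylsilyl)oxy]-6-formyl-1,5-dimethylcyclohex-3-ene-1-carboxylate | O=CC1C(C)(O[Si](C)(C)C(C)(C)C)C=CCC1(C)C(=O)OCC
F6 | step 3 | ethyl (1R,6R)-5-[(tert-butyldimethylsilyl)oxy]-6-[(4R,5R)-1,3-dimethyl-4,5-diphenylimidazolidin-2-yl]-1,5-dimethylcyclohex-3-ene-1-carboxylate | CN1[C@H](c2ccccc2)[C@@H](c2ccccc2)N(C)C1[C@@H]1C(C)(O[Si](C)(C)C(C)(C)C)C=CC[C@@]1(C)C(=O)OCC
F7 | step 9 | ethyl (13E)-15-(benzoyloxy)-8-oxo-17-norlabda-6,13-dien-18-oate | O=C1C=C[C@@H]2[C@](C)(CCC[C@@]2(C)C(=O)OCC)[C@H]1CC/C(C)=C/COC(=O)c1ccccc1
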